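A reading at 2.0 d is worth what the flask still does by then, so the time of reading is the first thing to hold against the runs.

| flask | solid substrate | reagent | remark | time |
|---|---|---|---|---|
| noon | 1.5 M | 1.2 M | the very flask that is asked about, followed so far |  |
| winter | 0.75 M | 1.2 M | run made earlier |  |
| flask | 1.5 M | 1.20 M |  | 2.0 d |

noon run (percent of the solid substrate charged): time / h: mono adduct / % = 4.00: 3.1; 8.00: 7.4; 15.0: 8.1; 25.0: 7.6; 50.0: 8.0

winter run (percent of the solid substrate charged): time / min: mono adduct / % = 10.0: 0.7; 30.0: 2.7; 60.0: 3.7; 80.0: 3.9; 120: 4.8

(scatter of a reading: 0.3 percentage points)

- as a solid, counted per litre of solution: solid substrate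
- additions leave the volume as it is
- at the start none of the solid substrate is in solution

- Wednesday's: change nothing and wait 4.0 d more
- Tuesday's: at 2.0 d take out 90% of the released group then present, then wait 4.0 d
- Thursday's: at 2.0 d add reagent, 50.0% of the amount charged, then wait 4.0 d

- mono adduct, in percent of the solid substrate first charged, at 2.0 d
- which option adds most mono adduct ("none" when 2 percentage points or less is all one gets) (Wednesday's / Tuesday's / Thursday's / none)
- mono adduct present, in percent of the solid substrate first charged, after Wednesday's
- mono adduct present, in percent of the solid substrate first charged, after Thursday's

In the noon run, which is this flask so far, mono adduct reads 3.1% of the solid substrate charged at 4.00 h and 7.4% at 8.00 h. The later readings then average 7.90% and stay flat within the scatter of 0.3 percentage points. Take the time of reading over the time by which the plateau is nearly reached, read here as 8.00 h: for this flask that gives 6.00, the bend number. Being above one, it puts a reading in this flask past the crossing where growth gives way to standstill, so my reckoning is the plateau at 2.0 d, and Wednesday's adds nothing.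

But one number is not enough: it says that mono adduct stands, not why. The reagent charged is 0.800 of the solid charge, while mono adduct holds a far smaller fraction. So if the plateau marks the end of free reagent, the rest of that reagent went elsewhere. Then Tuesday's has nothing to pull on, and Thursday's 0.400 of the solid charge, 5.06 times the plateau, carries mono adduct away. My choice is therefore none.

The forecast holds 7.9% now, 7.9% after Wednesday's, 9.8% after Thursday's and Tuesday's as best, reading the plateau thus: “I take this as equilibrium”.

The flask gives 8.12% at 2.0 d, 8.12% after Wednesday's and 0% after Thursday's. Tuesday's gains 0 points, so the best option is none.

    starting material + reagent → other mono adduct + released group (k = 0.220 M⁻¹ h⁻¹)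
    reagent + mono adduct → double product + released group (k = 3.80 M⁻¹ h⁻¹)
    solid substrate ⇌ starting material, rate k3*(cs3 - [starting material]) while solid is left; crystals form when [starting material] > cs3 (solubility = 0.670 M, k = 0.180 h⁻¹)
    starting material + reagent → mono adduct + released group (k = 6.10 M⁻¹ h⁻¹)
    reagent + other mono adduct → double product + released group (k = 2.20 M⁻¹ h⁻¹)
    starting material + released group → side product (k = 0.0950 M⁻¹ h⁻¹)

At a bend number of 6.00, mono adduct in this flask stands still at 2.0 d, with reagent, the limiting reagent, at 0% free at 48.0 h. The main reason for so low a level is the step from reagent + mono adduct to double product + released group: the run without that step gives 75.1% at 2.0 d instead of 8.12%.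

The same flask read at 12 h has a bend number of 1.50, above one, which places it on the plateau. It gives 8.12%.

All runs are simulated from invented constants; noise was put on by code.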